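With C1 the prenylated bridgehead beside C8 (CMe2), C7 the CH(prenyl), C6 the ring CH2, C5 the other bridgehead and C9 the bridging carbonyl, the bicycle is disconnected at C5–C6. C5 lies between the C4 and C9 carbonyls of ring A (C1–C5, C9), so it is a doubly stabilised enolate carbon; C6 is a primary carbon tethered to C1, so a six-membered enolendo alkylation closes ring B. In one pot an open-chain chloro keto ester undergoes Dieckmann closure of ring A (C4–C5), then the diketonate is C-alkylated by C6, creating quaternary C5. C7 (Evans alkylation), C1 (lactone-templated prenylation) and the C2 methyl enol ether are already set; C3-benzoylation finishes.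

Key step: step 14

Remarks on the chemistry: the numbering of the target bicyclo[3.3.1]nonane is used throughout; in the lactones, oxane C3, C4, C5 and C6 become C1, C8, C7 and C6. The hydroxy keto ester of step 11 is drawn open-chain although it should equilibrate with its six-membered lactols. The geometry of the methoxyacrylate formed in step 12 is left open because it should equilibrate in step 14. The descriptor of C5 changes from S to R in step 15 only because the benzoyl group alters the priorities; no bond at C5 is touched.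

Step 1
Reactants: 1 3,3-dimethylglutaric anhydride; 2 (S)-4-benzyloxazolidin-2-one
Product: 3 5-[(4S)-4-benzyl-2-oxo-1,3-oxazolidin-3-yl]-3,3-dimethyl-5-oxopentanoic acid
Conditions: n-BuLi, THF, −78 °C; then 1, −78 → 0 °C; 1 M HCl work-up
Reagents that add atoms: none
Why: Ring-opening N-acylation of the lithiated oxazolidinone by the cyclic anhydride should give the imide acid directly; no stereocenter is formed.

Step 2
Reactants: 3 imide acid; 4 prenyl bromide (1-bromo-3-methylbut-2-ene)
Product: 5 (4S)-5-[(4S)-4-benzyl-2-oxo-1,3-oxazolidin-3-yl]-3,3-dimethyl-4-(3-methylbut-2-en-1-yl)-5-oxopentanoic acid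
Conditions: NaN(SiMe3)2 (2.2 equiv), THF, −78 °C; then 4, −78 → −40 °C; dilute HCl work-up
Reagents that add atoms: none
Why: Evans asymmetric alkylation: the chelated Z sodium enolate of the imide (the carboxylate is a spectator) should be attacked by prenyl bromide on the face opposite the benzyl group, which sets C7.

Step 3
Reactants: 5 prenylated imide acid
Product: 7 (5S)-4,4-dimethyl-5-(3-methylbut-2-en-1-yl)oxan-2-one, via hydroxy acid 6 (not isolated)
Conditions: LiOt-Bu (1 equiv), then LiBH4, THF–MeOH, 0 °C; then 1 M HCl, 25 °C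
Reagents that add atoms: none
Why: Reductive cleavage of the N-acyl oxazolidinone by LiBH4 (the acid is first converted into its carboxylate so that no borane forms) should give the primary alcohol, and the acidic work-up should close the gem-dimethyl-assisted δ-lactone; C7 is no longer enolisable.

Step 4
Reactants: 7 lactone; 8 N-methoxy-N-methylacetamide
Product: 9 (5S)-3-acetyl-4,4-dimethyl-5-(3-methylbut-2-en-1-yl)oxan-2-one (C3 epimers and enol)
Conditions: LiN(i-Pr)2, THF, −78 °C; then 8, −78 → 0 °C; aq. NH4Cl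
Reagents that add atoms: none
Why: Crossed Claisen-type C-acylation of the lactone lithium enolate by a Weinreb amide, whose stable chelate prevents over-addition; the new C3 center is enolised and irrelevant.

Step 5
Reactants: 2 (S)-4-benzyloxazolidin-2-one; 10 3-methylbut-2-enoyl chloride
Product: 11 (4S)-4-benzyl-3-(3-methylbut-2-enoyl)-1,3-oxazolidin-2-one
Conditions: n-BuLi, THF, −78 °C; then 10, −78 → 0 °C
Reagents that add atoms: none
Why: N-acylation of the lithiated Evans auxiliary with the acid chloride; no stereocenter is formed.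

Step 6
Reactants: 11 N-senecioyl oxazolidinone; 4 prenyl bromide
Product: 12 (4S)-4-benzyl-3-[(2S)-5-methyl-2-(prop-1-en-2-yl)hex-4-enoyl]-1,3-oxazolidin-2-one
Conditions: NaN(SiMe3)2, THF, −78 °C; then 4, −78 → −30 °C
Reagents that add atoms: none
Why: Deconjugative Evans alkylation: γ-deprotonation gives the extended sodium enolate, which should be alkylated at the α-carbon anti to the benzyl group, setting the lavandulyl stereocenter and leaving the isopropenyl group.

Step 7
Reactants: 12 lavandulyl imide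
Product: 13 (S)-lavandulol, (2S)-5-methyl-2-(prop-1-en-2-yl)hex-4-en-1-ol
Conditions: LiBH4, Et2O, H2O (1 equiv), 0 °C; aq. NH4Cl
Reagents that add atoms: none
Why: Reductive removal of the auxiliary with LiBH4 should give the alcohol without migration of the β,γ-double bond or loss of configuration.

Step 8
Reactants: 13 (S)-lavandulol
Product: 14 (S)-lavandulyl iodide, (3S)-3-(iodomethyl)-2,6-dimethylhepta-1,5-diene
Conditions: PPh3, I2, imidazole, CH2Cl2, 0 °C
Reagents that add atoms: iodine, II
Why: Appel-type iodination of the primary alcohol; the stereocenter is not involved.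

Step 9
Reactants: 9 acetyl lactone; 14 (S)-lavandulyl iodide
Product: 15 (5S)-4,4-dimethyl-5-(3-methylbut-2-en-1-yl)-3-[(4S)-7-methyl-4-(prop-1-en-2-yl)oct-6-enoyl]oxan-2-one (C3 epimers and enol)
Conditions: LiN(i-Pr)2 (2.2 equiv), THF, 0 °C; then 14, THF–DMPU, 0 → 25 °C; aq. NH4Cl
Reagents that add atoms: none
Why: β-Dicarbonyl dianion alkylation: the dianion of the β-keto lactone should react at its terminal (γ) carbon, the future C5, with the primary iodide.

Step 10
Reactants: 15 β-keto lactone; 4 prenyl bromide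
Product: 16 (3S,5S)-4,4-dimethyl-3,5-bis(3-methylbut-2-en-1-yl)-3-[(4S)-7-methyl-4-(prop-1-en-2-yl)oct-6-enoyl]oxan-2-one (the two ring prenyl groups trans)
Conditions: NaH, THF, 0 °C; then 4, 0 → 25 °C; aq. NH4Cl
Reagents that add atoms: none
Why: C-alkylation of the β-keto lactone enolate: with the C5 prenyl group equatorial the electrophile should enter axially on the face anti to the axial 4-methyl group, so the new prenyl group is trans to the C5 prenyl group, which is the C1 configuration of the target.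

Step 11
Reactants: 16 diprenylated keto lactone; 17 methyl acetate
Product: 18 methyl (4S,8S)-4-[(3S)-4-hydroxy-2-methyl-3-(3-methylbut-2-en-1-yl)butan-2-yl]-11-methyl-4-(3-methylbut-2-en-1-yl)-3,5-dioxo-8-(prop-1-en-2-yl)dodec-10-enoate
Conditions: LiN(i-Pr)2 and 17 (4 equiv each), THF, −78 °C; then 16, −78 → −20 °C; aq. NH4Cl
Reagents that add atoms: none
Why: Claisen acylation of the lithium enolate of methyl acetate by the lactone carbonyl (C2) should open the ring to the δ-hydroxy β-keto ester, whose deprotonation drives the step; the first equivalent of enolate converts the C9 ketone into its enolate, which protects it from addition and from retro-Claisen cleavage.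

Step 12
Reactants: 18 hydroxy β-keto ester
Product: 19 methyl (4R,8S)-4-[(3S)-4-hydroxy-2-methyl-3-(3-methylbut-2-en-1-yl)butan-2-yl]-3-methoxy-11-methyl-4-(3-methylbut-2-en-1-yl)-5-oxo-8-(prop-1-en-2-yl)dodeca-2,10-dienoate (E/Z mixture at the 2,3-double bond)
Conditions: Me2SO4 (1.2 equiv), Cs2CO3, DMF, 0 °C
Reagents that add atoms: dimethyl sulfate, COS(=O)(=O)OC
Why: O-alkylation of the dissociated cesium enolate of the β-keto ester by a hard alkylating agent should place the methyl group on the C2 oxygen only, because C2 is the only ketone of a β-keto ester unit; this fixes the position of the methoxy group.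

Step 13
Reactants: 19 methoxyacrylate alcohol
Product: 20 methyl (4R,8S)-4-[(3S)-4-chloro-2-methyl-3-(3-methylbut-2-en-1-yl)butan-2-yl]-3-methoxy-11-methyl-4-(3-methylbut-2-en-1-yl)-5-oxo-8-(prop-1-en-2-yl)dodeca-2,10-dienoate (E/Z mixture)
Conditions: PPh3, N-chlorosuccinimide, THF, 0 → 25 °C
Reagents that add atoms: N-chlorosuccinimide, O=C1CCC(=O)N1Cl
Why: Appel-type chlorination of the primary alcohol under neutral conditions; a chloride is chosen because it should survive the Claisen stage of step 14.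

Step 14
Reactants: 20 chloro keto methoxyacrylate
Product: 22 (1R,5S,7R)-2-methoxy-8,8-dimethyl-1,7-bis(3-methylbut-2-en-1-yl)-5-[(2R)-5-methyl-2-(prop-1-en-2-yl)hex-4-en-1-yl]bicyclo[3.3.1]non-2-ene-4,9-dione, via monocyclic chloro diketone 21 (not isolated)
Conditions: KOt-Bu (1.3 equiv), t-BuOH–THF, 25 °C; then NaI (0.2 equiv), 60 °C
Reagents that add atoms: none
Why: KOt-Bu forms the C5 enolate of the C9 ketone, which attacks the C4 ester carbonyl in a Dieckmann-type Claisen condensation (6-exo-trig; only the E-methoxyacrylate can close and the isomers should interconvert by reversible conjugate addition of the liberated methoxide), and deprotonation of the new 1,3-diketone drives the closure of ring A to completion. After chloride–iodide exchange the potassium diketonate is alkylated at C5 by the primary carbon C6 (6-(enolendo)-exo-tet), which closes ring B through the C5–C6 bond and makes C5 quaternary. The closest known reactions are the Dieckmann condensation and the α,α'-annulation of cyclic β-dicarbonyl compounds with 1,3-dihalides to bicyclo[3.3.1]nonan-9-ones, whose second stage is the same intramolecular enolate alkylation. C5 is the only new stereocenter and has no free choice, because C6 can reach only the face of the ring-A enolate on which the C1–C8 bond lies, through a chair of ring B in which the C1 and C7 prenyl groups are equatorial, so C1 and C7 dictate C5. The step needs carbon over oxygen alkylation (O9) and reaction at C5 and not at C3; the enolendo geometry, the soft iodide, the hydrogen-bonding co-solvent that shields the enolate oxygen and the fact that C3 is a vinylic carbon of the enol ether should secure this.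

Step 15
Reactants: 22 bicyclic vinylogous ester; 23 benzoyl chloride
Product: 24 (1R,5R,7R)-3-benzoyl-2-methoxy-8,8-dimethyl-1,7-bis(3-methylbut-2-en-1-yl)-5-[(2R)-5-methyl-2-(prop-1-en-2-yl)hex-4-en-1-yl]bicyclo[3.3.1]non-2-ene-4,9-dione
Conditions: lithium 2,2,6,6-tetramethylpiperidide, THF, −78 °C; then 23, −78 → −40 °C
Reagents that add atoms: none
Why: Lithiation of the vinylic C3–H of the β-methoxy enone and C-acylation with benzoyl chloride, a known reaction of bicyclic vinylogous esters of this family; both bridgeheads are quaternary, so no other position should be deprotonated.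

Compound list

1 | 3,3-dimethylglutaric anhydride | CC1(C)CC(=O)OC(=O)C1 | starting material
2 | (S)-4-benzyloxazolidin-2-one | O=C1N[C@@H](Cc2ccccc2)CO1 | starting material
3 | 5-[(4S)-4-benzyl-2-oxo-1,3-oxazolidin-3-yl]-3,3-dimethyl-5-oxopentanoic acid | OC(=O)CC(C)(C)CC(=O)N1[C@@H](Cc2ccccc2)COC1=O | intermediate
4 | prenyl bromide (1-bromo-3-methylbut-2-ene) | CC(C)=CCBr | starting material
5 | (4S)-5-[(4S)-4-benzyl-2-oxo-1,3-oxazolidin-3-yl]-3,3-dimethyl-4-(3-methylbut-2-en-1-yl)-5-oxopentanoic acid | OC(=O)CC(C)(C)[C@H](CC=C(C)C)C(=O)N1[C@@H](Cc2ccccc2)COC1=O | intermediate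
6 | hydroxy acid (not isolated): (4S)-5-hydroxy-3,3-dimethyl-4-(3-methylbut-2-en-1-yl)pentanoic acid | OC(=O)CC(C)(C)[C@H](CC=C(C)C)CO | intermediate
7 | (5S)-4,4-dimethyl-5-(3-methylbut-2-en-1-yl)oxan-2-one | O=C1CC(C)(C)[C@H](CC=C(C)C)CO1 | intermediate
8 | N-methoxy-N-methylacetamide | CC(=O)N(C)OC | starting material
9 | (5S)-3-acetyl-4,4-dimethyl-5-(3-methylbut-2-en-1-yl)oxan-2-one | CC(=O)C1C(=O)OC[C@@H](CC=C(C)C)C1(C)C | intermediate
10 | 3-methylbut-2-enoyl chloride | CC(C)=CC(Cl)=O | starting material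
11 | (4S)-4-benzyl-3-(3-methylbut-2-enoyl)-1,3-oxazolidin-2-one | CC(C)=CC(=O)N1[C@@H](Cc2ccccc2)COC1=O | intermediate
12 | (4S)-4-benzyl-3-[(2S)-5-methyl-2-(prop-1-en-2-yl)hex-4-enoyl]-1,3-oxazolidin-2-one | C=C(C)[C@H](CC=C(C)C)C(=O)N1[C@@H](Cc2ccccc2)COC1=O | intermediate
13 | (S)-lavandulol, (2S)-5-methyl-2-(prop-1-en-2-yl)hex-4-en-1-ol | C=C(C)[C@H](CC=C(C)C)CO | intermediate
14 | (S)-lavandulyl iodide, (3S)-3-(iodomethyl)-2,6-dimethylhepta-1,5-diene | C=C(C)[C@H](CC=C(C)C)CI | intermediate
15 | (5S)-4,4-dimethyl-5-(3-methylbut-2-en-1-yl)-3-[(4S)-7-methyl-4-(prop-1-en-2-yl)oct-6-enoyl]oxan-2-one | O=C1OC[C@@H](CC=C(C)C)C(C)(C)C1C(=O)CC[C@@H](CC=C(C)C)C(C)=C | intermediate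
16 | (3S,5S)-4,4-dimethyl-3,5-bis(3-methylbut-2-en-1-yl)-3-[(4S)-7-methyl-4-(prop-1-en-2-yl)oct-6-enoyl]oxan-2-one | O=C1OC[C@@H](CC=C(C)C)C(C)(C)[C@@]1(CC=C(C)C)C(=O)CC[C@@H](CC=C(C)C)C(C)=C | intermediate
17 | methyl acetate | COC(C)=O | starting material
18 | methyl (4S,8S)-4-[(3S)-4-hydroxy-2-methyl-3-(3-methylbut-2-en-1-yl)butan-2-yl]-11-methyl-4-(3-methylbut-2-en-1-yl)-3,5-dioxo-8-(prop-1-en-2-yl)dodec-10-enoate | OC[C@@H](CC=C(C)C)C(C)(C)[C@@](CC=C(C)C)(C(=O)CC[C@@H](CC=C(C)C)C(C)=C)C(=O)CC(=O)OC | intermediate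
19 | methyl (4R,8S)-4-[(3S)-4-hydroxy-2-methyl-3-(3-methylbut-2-en-1-yl)butan-2-yl]-3-methoxy-11-methyl-4-(3-methylbut-2-en-1-yl)-5-oxo-8-(prop-1-en-2-yl)dodeca-2,10-dienoate (E/Z) | OC[C@@H](CC=C(C)C)C(C)(C)[C@@](CC=C(C)C)(C(=O)CC[C@@H](CC=C(C)C)C(C)=C)C(OC)=CC(=O)OC | intermediate
20 | methyl (4R,8S)-4-[(3S)-4-chloro-2-methyl-3-(3-methylbut-2-en-1-yl)butan-2-yl]-3-methoxy-11-methyl-4-(3-methylbut-2-en-1-yl)-5-oxo-8-(prop-1-en-2-yl)dodeca-2,10-dienoate (E/Z) | ClC[C@@H](CC=C(C)C)C(C)(C)[C@@](CC=C(C)C)(C(=O)CC[C@@H](CC=C(C)C)C(C)=C)C(OC)=CC(=O)OC | intermediate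
21 | monocyclic chloro diketone (not isolated): (4R)-4-[(3S)-4-chloro-2-methyl-3-(3-methylbut-2-en-1-yl)butan-2-yl]-3-methoxy-4-(3-methylbut-2-en-1-yl)-6-[(2R)-5-methyl-2-(prop-1-en-2-yl)hex-4-en-1-yl]cyclohex-2-ene-1,5-dione, ring C6 (the future C5) epimerisable | ClC[C@@H](CC=C(C)C)C(C)(C)[C@@]1(CC=C(C)C)C(=O)C(C[C@@H](CC=C(C)C)C(C)=C)C(=O)C=C1OC | intermediate
22 | (1R,5S,7R)-2-methoxy-8,8-dimethyl-1,7-bis(3-methylbut-2-en-1-yl)-5-[(2R)-5-methyl-2-(prop-1-en-2-yl)hex-4-en-1-yl]bicyclo[3.3.1]non-2-ene-4,9-dione | C=C(C)[C@H](CC=C(C)C)C[C@@]12C[C@@H](CC=C(C)C)C(C)(C)[C@@](CC=C(C)C)(C1=O)C(OC)=CC2=O | intermediate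
23 | benzoyl chloride | O=C(Cl)c1ccccc1 | starting material
24 | (1R,5R,7R)-3-benzoyl-2-methoxy-8,8-dimethyl-1,7-bis(3-methylbut-2-en-1-yl)-5-[(2R)-5-methyl-2-(prop-1-en-2-yl)hex-4-en-1-yl]bicyclo[3.3.1]non-2-ene-4,9-dione | C=C(C)[C@H](CC=C(C)C)C[C@@]12C[C@@H](CC=C(C)C)C(C)(C)[C@@](CC=C(C)C)(C1=O)C(OC)=C(C(=O)c1ccccc1)C2=O | target

Total steps: 15. Longest linear sequence: 11 steps (steps 1–4, then 9–15; the branch of steps 5–8, then 9–15, is equally long).

Steps most likely to fail

1. Step 14 (key step). The diketonate may be alkylated on oxygen (O9) instead of on C5, or the Claisen closure may stall if the geometric isomers of the methoxyacrylate exchange slowly. Fallback: the order of the two ring closures is reversed, setting out from 19. PPh3, I2 and imidazole (CH2Cl2, 0 °C) should give the primary iodide methyl (4R,8S)-4-[(3S)-4-iodo-2-methyl-3-(3-methylbut-2-en-1-yl)butan-2-yl]-3-methoxy-11-methyl-4-(3-methylbut-2-en-1-yl)-5-oxo-8-(prop-1-en-2-yl)dodeca-2,10-dienoate F1. KN(SiMe3)2 (1.05 equiv, THF, −78 → 0 °C) then forms the simple potassium enolate of the C9 ketone, which should be alkylated at C5 by the iodide. This 6-(enolendo)-exo-tet closure of a monoketone enolate is known to be carbon-selective and should outrun acylation by the deactivated vinylogous carbonate ester. It gives the ring-B cyclohexanone methyl 3-[(1R,3R)-2,2-dimethyl-1,3-bis(3-methylbut-2-en-1-yl)-5-[(2R)-5-methyl-2-(prop-1-en-2-yl)hex-4-en-1-yl]-6-oxocyclohexyl]-3-methoxyprop-2-enoate F2. A second charge of KN(SiMe3)2 (THF, 0 → 40 °C) forms the fully substituted C5 enolate irreversibly. Its Claisen acylation by the ester, as in condensations of esters with a single α-hydrogen under strong amide bases, closes ring A and comes back to 22.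

2. Step 11. The hindered, α-quaternary lactone carbonyl may not accept the ester enolate, the enolate may add to the C9 ketone instead, or the C9 acyl group may be lost by retro-Claisen cleavage. Fallback from 16: AlMe3 and MeNH(OMe)·HCl (CH2Cl2, 0 → 40 °C) should open the lactone under Lewis-acid activation to the hydroxy Weinreb amide (2S,6S)-2-[(3S)-4-hydroxy-2-methyl-3-(3-methylbut-2-en-1-yl)butan-2-yl]-N-methoxy-N,9-dimethyl-2-(3-methylbut-2-en-1-yl)-3-oxo-6-(prop-1-en-2-yl)dec-8-enamide F3. TBSCl and imidazole give its tert-butyldimethylsilyl ether F4. The lithium enolate of methyl acetate adds to the Weinreb amide, whose chelate is not reversed, to give the silylated β-keto ester F5. Me2SO4 and Cs2CO3 give the silylated methoxyacrylate F6, and Bu4NF buffered with AcOH returns to 19.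

3. Step 10. The hindered enolate may be alkylated on oxygen or with poor facial selectivity. Fallback from 15: a Tsuji–Trost allylation (NaH, Pd(PPh3)4 as the zerovalent palladium catalyst, allyl acetate, THF), in which the soft enolate attacks the π-allyl complex at carbon on the same face as in step 10, should give the C3-allyl lactone (3S,5S)-4,4-dimethyl-5-(3-methylbut-2-en-1-yl)-3-[(4S)-7-methyl-4-(prop-1-en-2-yl)oct-6-enoyl]-3-(prop-2-en-1-yl)oxan-2-one F7. Cross-metathesis with 2-methylbut-2-ene (second-generation Grubbs catalyst, RuCl2(=CHPh)(H2IMes)(PCy3), CH2Cl2, 40 °C) converts the allyl group into a prenyl group and comes back to 16. The prenyl groups exchange only degenerately and the 1,1-disubstituted isopropenyl group should react slowly.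

Further compounds

F1 | step 14 | methyl (4R,8S)-4-[(3S)-4-iodo-2-methyl-3-(3-methylbut-2-en-1-yl)butan-2-yl]-3-methoxy-11-methyl-4-(3-methylbut-2-en-1-yl)-5-oxo-8-(prop-1-en-2-yl)dodeca-2,10-dienoate | IC[C@@H](CC=C(C)C)C(C)(C)[C@@](CC=C(C)C)(C(=O)CC[C@@H](CC=C(C)C)C(C)=C)C(OC)=CC(=O)OC
F2 | step 14 | methyl 3-[(1R,3R)-2,2-dimethyl-1,3-bis(3-methylbut-2-en-1-yl)-5-[(2R)-5-methyl-2-(prop-1-en-2-yl)hex-4-en-1-yl]-6-oxocyclohexyl]-3-methoxyprop-2-enoate (ring C5 epimers) | COC(=O)C=C(OC)[C@]1(CC=C(C)C)C(=O)C(C[C@@H](CC=C(C)C)C(C)=C)C[C@@H](CC=C(C)C)C1(C)C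
F3 | step 11 | (2S,6S)-2-[(3S)-4-hydroxy-2-methyl-3-(3-methylbut-2-en-1-yl)butan-2-yl]-N-methoxy-N,9-dimethyl-2-(3-methylbut-2-en-1-yl)-3-oxo-6-(prop-1-en-2-yl)dec-8-enamide | OC[C@@H](CC=C(C)C)C(C)(C)[C@@](CC=C(C)C)(C(=O)CC[C@@H](CC=C(C)C)C(C)=C)C(=O)N(C)OC
F4 | step 11 | tert-butyldimethylsilyl ether of F3 | CC(C)(C)[Si](C)(C)OC[C@@H](CC=C(C)C)C(C)(C)[C@@](CC=C(C)C)(C(=O)CC[C@@H](CC=C(C)C)C(C)=C)C(=O)N(C)OC
F5 | step 11 | tert-butyldimethylsilyl ether of 18 | CC(C)(C)[Si](C)(C)OC[C@@H](CC=C(C)C)C(C)(C)[C@@](CC=C(C)C)(C(=O)CC[C@@H](CC=C(C)C)C(C)=C)C(=O)CC(=O)OC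
F6 | step 11 | tert-butyldimethylsilyl ether of 19 | CC(C)(C)[Si](C)(C)OC[C@@H](CC=C(C)C)C(C)(C)[C@@](CC=C(C)C)(C(=O)CC[C@@H](CC=C(C)C)C(C)=C)C(OC)=CC(=O)OC
F7 | step 10 | (3S,5S)-4,4-dimethyl-5-(3-methylbut-2-en-1-yl)-3-[(4S)-7-methyl-4-(prop-1-en-2-yl)oct-6-enoyl]-3-(prop-2-en-1-yl)oxan-2-one | O=C1OC[C@@H](CC=C(C)C)C(C)(C)[C@@]1(CC=C)C(=O)CC[C@@H](CC=C(C)C)C(C)=C
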